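The runs stem from a simulated flask from invented constants, noise included.

A percentage point of target in these flasks is 0.100 mM, and I count in that unit. Grey is the flask asked about, followed so far; amber ran earlier at 20 °C with 0.30 mM of free catalyst.

| setting | grey | amber | flask |
|---|---|---|---|
| starting material | 10 mM | 10 mM | 10 mM |
| reagent | 15 mM | 15 mM | 15.0 mM |
| free catalyst | 0.20 mM | 0.30 mM | 0.20 mM |
| second catalyst | 1.2 mM | 1.2 mM | 1.2 mM |
| temperature | 25 °C | 20 °C | 25 °C |
| remark | the very flask that is asked about, followed so far | run made earlier |  |
| time |  |  | 3.0 h |

| run | time / min | target / % |
|---|---|---|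
| grey | 25.0 | 28.6 |
| grey | 50.0 | 28.9 |
| grey | 80.0 | 28.7 |
| grey | 90.0 | 28.1 |
| grey | 120 | 28.8 |
| grey | 150 | 28.6 |
| grey | 180 | 28.9 |
| amber | 3.00 | 40.5 |
| amber | 6.00 | 36.5 |
| amber | 8.00 | 31.9 |
| amber | 12.0 | 26.0 |
| amber | 15.0 | 23.2 |
| amber | 20.0 | 23.0 |

(standard deviation of a reading: 0.5 percentage points)

- Tuesday's: at 3.0 h take out 90% of the target then present, then wait 6.0 h
- Friday's: at 3.0 h add reagent, 100% of the amount charged, then wait 6.0 h
- Saturday's: at 3.0 h add free catalyst, 100% of the amount charged, then wait 6.0 h
- Wednesday's: at 3.0 h raise the temperature by 20 K, then wait 6.0 h
- Thursday's: change nothing and wait 6.0 h more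

- removed target is counted in
- "the catalyst" is free catalyst with its forms; second catalyst is a second catalyst
- additions bring no volume worth counting

1. target, in percent of the starting material first charged, at 3.0 h
2. what to do for the largest gain in target; "none" if nothing gains more than 2 percentage points (Tuesday's / Friday's / Saturday's / Wednesday's / Thursday's / none)
3. target present, with what was taken out counted in, in percent of the starting material first charged, after Tuesday's
4. target present, with what was taken out counted in, in percent of the starting material first charged, after Saturday's

Grey stays flat from 25.0 min on, with a mean of 28.7%, while amber falls from 40.5% and its last two readings average 23.1%. Two extreme flasks can be done in the head. In the first, target is a dead end that spare reagent eats one for one until the reagent runs out: the spare 5.00 mM then leaves 50.0% of target in both runs, and neither removal nor heat gains anything. In the second, target exchanges with one other form, and the whole charge divides by temperature; I call the part standing as target the standing share, which is thermodynamic control. The readings lie at this second end: the same amounts of starting material and reagent stop at different levels, and neither level is the dead-end one. The runs differ in free catalyst as well as in temperature, and I put the gap between them on temperature, taking a catalyst to change a pace, not a split. Grey is flat by 25.0 min, and the wait of 6.0 h is far longer, so the exchange has time to finish.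

So I reckon 28.7% now. At this end I take Thursday's, Friday's and Saturday's to leave the share where it stands, as the exchange has no reagent in it and extra free catalyst is taken to change its pace. Tuesday's needs two rounds: the first takes out 25.8%, and the second divides the remaining 74.2% by the same share, giving 47.1% counted in, a gain of 18 percentage points. For Wednesday's I use the ratio of other form to target as read, 2.49 in grey and 3.33 in amber. The rise of 20 K is 4 times the gap between those runs, so I reckon the ratio at 0.779, the share at 56.2%, and the gain at 28 points, which makes Wednesday's my choice.

The forecast, differing on the choice and on Tuesday's, gave 28.7% now, none as the choice, 28.7% after Tuesday's and 28.7% after Saturday's, with the words “Removing target does not regenerate it, since it is not a reversible equilibrium”.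

    starting material + free catalyst ⇌ free catalyst + open intermediate (K = 2.90, k = 110 M⁻¹ s⁻¹, Ea = 41.0 kJ mol⁻¹, ΔH = −39.0 kJ mol⁻¹)
    second catalyst + open intermediate ⇌ catalyst intermediate (K = 25.0 M⁻¹, k = 150 M⁻¹ s⁻¹, Ea = 42.0 kJ mol⁻¹, ΔH = −48.0 kJ mol⁻¹)
    reagent + catalyst intermediate → second catalyst + target (k = 32.0 M⁻¹ s⁻¹, Ea = 44.0 kJ mol⁻¹)
    target + free catalyst ⇌ isomer of the product + free catalyst, rate k4*[free catalyst]*[target] forward; the back reaction follows from the equilibrium constant (K = 2.50, k = 23.0 M⁻¹ s⁻¹, Ea = 43.0 kJ mol⁻¹, ΔH = −47.0 kJ mol⁻¹)
    (constants at 25 °C)

The flask gives 28.6% now and Wednesday's as the choice, with a gain of 28 points; Tuesday's ends at 46.9% and Saturday's at 28.6%. Target passes to the isomer of the product with a forward half-life, that step alone with the other concentrations as charged, of 2.5 min, shorter than the 3.0 h. The standing share leaves 71.3% for the other form, and the isomer of the product holds 71.4% at that time.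

The repeat at 10 °C lies 3 gaps below grey, so I reckon the share there at 14.4%. That flask gives 12.8% of target beside 87.2% of the isomer of the product.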